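**Retrosynthetic overview**
1. Target 8 ⇐ hydrolysis of the vinylogous methyl ester of hydroxy-methoxyquinone 7 (same pot).
2. 7 ⇐ methoxyquinone 5 by forming the C5–O bond: oxygen-atom transfer from a pyridine N-oxide to the quinone C–H (new reaction, key step).
3. 5 ⇐ arene 4 by oxidative demethylation of the para-dimethoxy pair.
4. 4 ⇐ 1,2,4-trimethoxybenzene 1 + 1-bromohexadecane 2 by lithiation at C3 and alkylation.
5. Rings: the single six-membered carbocycle is bought intact in 1; no ring is formed.

Assumption: the target has no stereocentre and no stereogenic double bond (it is achiral), so there is no enantiomer to select; the chain is read as n-hexadecyl (C16).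

**Route**

Step 1
Reactants: 1 1,2,4-trimethoxybenzene; 2 1-bromohexadecane
Product: 4 2-hexadecyl-1,3,4-trimethoxybenzene, via (2,3,6-trimethoxyphenyl)lithium 3 (not isolated)
Conditions: 1 (1.3 equiv), n-BuLi (1.25 equiv), TMEDA, THF, 0 °C → rt, 1 h; then 2 (1.0 equiv), rt → 50 °C, 12 h
Reagents that add atoms: none
Why: Directed ortho-metalation occurs at C3, the only position flanked by two methoxy groups, and the aryllithium is alkylated by the primary bromide (SN2), which puts the chain between two oxygens with the third oxygen already in place; no stereocentre is formed.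

Step 2
Reactants: 4 2-hexadecyl-1,3,4-trimethoxybenzene
Product: 5 3-hexadecyl-2-methoxy-1,4-benzoquinone
Conditions: 4 in MeCN/CH2Cl2 added dropwise to (NH4)2Ce(NO3)6 (2.5 equiv), MeCN/H2O 3:1, 0 °C, 30 min
Reagents that add atoms: water, O
Why: Oxidative demethylation by tetravalent cerium converts the para-dimethoxy pair into the p-quinone, with the carbonyl oxygens coming from water by aryl–O cleavage. The third methoxy group survives as a vinylogous ester, and inverse addition keeps the radical cation dilute to suppress biaryl coupling.

Step 3
Reactants: 5 3-hexadecyl-2-methoxy-1,4-benzoquinone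
Product: 8 3-hexadecyl-2,5-dihydroxy-1,4-benzoquinone, via aryloxypyridinium phenolate 6 (not isolated), via 3-hexadecyl-5-hydroxy-2-methoxy-1,4-benzoquinone 7 (not isolated)
Conditions: 2,6-lutidine N-oxide (2.0 equiv), Sc(OTf)3 (10 mol %), 4 Å MS, MeCN/CH2Cl2 1:1, 0 → 40 °C; evaporate; 2 M NaOH aq, EtOH, 70 °C, N2; then 2 M HCl
Reagents that add atoms: 2,6-lutidine N-oxide (2,6-dimethylpyridine 1-oxide), Cc1cccc(C)[n+]1[O-]; sodium hydroxide, [Na+].[OH-]
Why: Proposed new method: nucleophilic oxygen-atom transfer from a pyridine N-oxide to a quinone C–H position, redox-neutral at the quinone. Sc(OTf)3 chelated between the C1 carbonyl and the C2 methoxy oxygen activates the C1(=O)–C6=C5 enone, while the C4 carbonyl is a deactivated vinylogous ester, so the N-oxide oxygen adds at C5 (oxa-Michael, the site amines, thiols and acetate take on 2-methoxyquinones). Enolisation gives aryloxypyridinium phenolate 6, whose ortho phenolate expels 2,6-lutidine by heterolysis of the weak N–O bond (equivalently E1cB loss of the pyridine from the keto tautomer, as in Ganem/Kornblum N-oxide oxidations), giving hydroxyquinone 7 without external oxidant. The hindered lutidine does not add to the quinone, and 7 is a deactivated anion, so no second addition occurs. Aqueous NaOH then cleaves the remaining vinylogous methyl ester by addition–elimination to give 8. The closest known reaction types are vicarious nucleophilic hydroxylation of nitroarenes by hydroperoxide anions, Thiele–Winter conjugate oxygenation of quinones, and N-oxide oxygen transfer to activated π-electrophiles; no stereocentre is formed.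

**Compound list**
1 | 1,2,4-trimethoxybenzene | COc1ccc(OC)c(OC)c1 | starting material
2 | 1-bromohexadecane | CCCCCCCCCCCCCCCCBr | starting material
3 | (2,3,6-trimethoxyphenyl)lithium | [Li]c1c(OC)ccc(OC)c1OC | intermediate
4 | 2-hexadecyl-1,3,4-trimethoxybenzene (hexadecyl between the 1- and 3-methoxy groups) | CCCCCCCCCCCCCCCCc1c(OC)ccc(OC)c1OC | intermediate
5 | 3-hexadecyl-2-methoxy-1,4-benzoquinone | CCCCCCCCCCCCCCCCC1=C(OC)C(=O)C=CC1=O | intermediate
6 | 6-[(2,6-dimethylpyridin-1-ium-1-yl)oxy]-2-hexadecyl-4-hydroxy-3-methoxyphenolate (zwitterion) | CCCCCCCCCCCCCCCCc1c(OC)c(O)cc(O[n+]2c(C)cccc2C)c1[O-] | intermediate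
7 | 3-hexadecyl-5-hydroxy-2-methoxy-1,4-benzoquinone | CCCCCCCCCCCCCCCCC1=C(OC)C(=O)C=C(O)C1=O | intermediate
8 | 3-hexadecyl-2,5-dihydroxy-1,4-benzoquinone (achiral) | CCCCCCCCCCCCCCCCC1=C(O)C(=O)C=C(O)C1=O | target

**Totals**
Total step count: 3. Longest linear sequence: 3.

**Steps most likely to fail, with fallbacks**

Step 3 (the proposed new C–O bond formation). Risks: the N-oxide may be too weak a nucleophile or be sequestered by scandium, or it may add at C6 and give the 2,6-dihydroxy isomer after hydrolysis. Fallback with known chemistry, setting out from 5: Thiele–Winter acetoxylation (Ac2O, catalytic H2SO4, rt) adds acetate at C5 and acetylates the resulting hydroquinone to give 6-hexadecyl-5-methoxybenzene-1,2,4-triyl triacetate F3. Saponification with 2 M NaOH in MeOH/H2O open to air removes the three acetates, the hydroxyhydroquinone autoxidises in the flask to 7, and continued heating hydrolyses the methyl vinylogous ester. Acidification with HCl returns the route at 8.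

Step 2 (oxidative demethylation). Risks: the radical cation of the electron-rich trimethoxyarene may couple at the free position para to the 3-methoxy group to give biaryl or diquinone, or some o-quinone may form. Fallback, setting out from 4: anodic oxidation in 1% KOH/MeOH with THF cosolvent (carbon anode, undivided cell, 0 °C, constant current) traps the oxidised arene as the quinone bisketal 2-hexadecyl-1,3,3,6,6-pentamethoxycyclohexa-1,4-diene F2, which fixes the para pattern. Brief treatment with dilute aqueous HCl in acetone at 0 °C hydrolyses both ketals and returns the route at 5.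

Step 1 (alkylation of the hindered aryllithium). Risks: slow SN2 at the doubly ortho-substituted aryllithium, with E2 to 1-hexadecene and halogen–metal exchange competing. Fallback, setting out from aryllithium 3 generated as in step 1: addition to hexadecanal (CCCCCCCCCCCCCCCC=O) in THF at −78 °C gives 1-(2,3,6-trimethoxyphenyl)hexadecan-1-ol F1 (racemic; the stereocentre is removed in the next operation). Ionic hydrogenation of this electron-rich benzylic alcohol (Et3SiH, CF3CO2H, CH2Cl2, 0 °C → rt) returns the route at 4.

**Further compounds**
F1 | step 1 | 1-(2,3,6-trimethoxyphenyl)hexadecan-1-ol (racemic) | CCCCCCCCCCCCCCCC(O)c1c(OC)ccc(OC)c1OC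
F2 | step 2 | 2-hexadecyl-1,3,3,6,6-pentamethoxycyclohexa-1,4-diene | CCCCCCCCCCCCCCCCC1=C(OC)C(OC)(OC)C=CC1(OC)OC
F3 | step 3 | 6-hexadecyl-5-methoxybenzene-1,2,4-triyl triacetate | CCCCCCCCCCCCCCCCc1c(OC)c(OC(C)=O)cc(OC(C)=O)c1OC(C)=O
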